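**Retrosynthetic overview**

- Labels: ring A is the enal-bearing benzene (a1 carries the propenal, a4–O–C8, a5–O–C7). Ring B is the central benzene (b1–C7, b4–O–C7', b5–O–C8'). Ring C is the catechol on C7'. C9 and C9' are the CH2OH carbons on C8 and C8'.
- Feature: in each 1,4-dioxane one aryl–oxygen bond (a5–O on ring A, b5–O on ring B) lies ortho to the other ether oxygen of the same arene. Cutting both leaves the open-chain bis(2-bromoaryl ether) diol 19, which already holds C7, C8, C7' and C8'.
- Diol 19 comes from an auxiliary-controlled syn glycolate aldol (C7–C8, threo) between the ring A aryloxyacetyl imide 14 and the ring B aldehyde 9. Aldehyde 9 comes from SNAr (b4–O) of the erythro alcohol 6, made by Felkin addition (C7'–ring C) to (S)-glyceraldehyde acetonide.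
- Ring order: rings A, B and C are bought. Both dioxanes are closed together in one copper-catalysed operation. The ring A ester is then turned into the enal and the protecting groups come off last.

Key step: step 11

Remark: aldehyde 4 is assumed to be used directly after preparation because it oligomerises on storage; reagents pre-formed in the flask (5, 8, 11, 15) are numbered, salts formed reversibly by carbonate or amine bases are not.

**Route**

Step 1
Reactants: 1 4-bromocatechol
Product: 2 4-bromo-1,2-bis(methoxymethoxy)benzene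
Conditions: MOMCl, i-Pr2NEt, CH2Cl2, 0 °C → rt
Reagents that add atoms: chloromethyl methyl ether (MOMCl), COCCl
Why: Williamson-type O-alkylation of both phenols by the reactive α-chloro ether masks the catechol as base- and organometal-stable MOM acetals.

Step 2
Reactants: 3 (R)-(2,2-dimethyl-1,3-dioxolan-4-yl)methanol
Product: 4 (S)-2,2-dimethyl-1,3-dioxolane-4-carbaldehyde
Conditions: (COCl)2, DMSO, CH2Cl2, –78 °C; Et3N, –78 → 0 °C; used crude
Reagents that add atoms: none
Why: Swern oxidation converts the primary alcohol to the aldehyde at low temperature without epimerising the α-alkoxy centre that becomes C8' (the descriptor changes from R to S only through the CIP priorities).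

Step 3
Reactants: 2 4-bromo-1,2-bis(methoxymethoxy)benzene; 4 (S)-2,2-dimethyl-1,3-dioxolane-4-carbaldehyde
Product: 6 (R)-[3,4-bis(methoxymethoxy)phenyl][(4S)-2,2-dimethyl-1,3-dioxolan-4-yl]methanol, via arylmagnesium bromide 5 (not isolated)
Conditions: Mg, I2 (cat.), THF, 45 °C; then 4, THF, –78 → 0 °C
Reagents that add atoms: magnesium, [Mg] (retained only in intermediate 5)
Why: Grignard addition to the α-alkoxy aldehyde under non-chelating Felkin–Anh control (attack anti to the dioxolane C–O bond) should favour the anti (erythro) alcohol, setting C7' as R relative to the fixed C8' (S), with the syn epimer removed by chromatography.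

Step 4
Reactants: 6 anti alcohol; 7 3-bromo-4-fluorobenzaldehyde
Product: 9 3-bromo-4-{(R)-[3,4-bis(methoxymethoxy)phenyl][(4S)-2,2-dimethyl-1,3-dioxolan-4-yl]methoxy}benzaldehyde, via sodium alkoxide 8 (not isolated)
Conditions: NaH, DMF, 0 °C; then 7, 0 °C → rt
Reagents that add atoms: sodium hydride, [Na+].[H-] (sodium retained only in intermediate 8)
Why: Nucleophilic aromatic substitution (addition–elimination) of the alkoxide at the fluoride activated by the para formyl group and the ortho bromine forms the b4–O bond; the C7'–O bond is not touched, so C7' keeps its configuration, and the bromide meta to the formyl group is not displaced.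

Step 5
Reactants: 10 (R)-4-benzyl-1,3-oxazolidin-2-one
Product: 12 (R)-4-benzyl-3-(2-bromoacetyl)-1,3-oxazolidin-2-one, via lithium oxazolidinide 11 (not isolated)
Conditions: n-BuLi, THF, –78 °C; BrCH2COBr, –78 → 0 °C
Reagents that add atoms: n-butyllithium, [Li]CCCC (lithium retained only in intermediate 11); bromoacetyl bromide, BrCC(Br)=O
Why: N-acylation of the lithiated oxazolidinone by the acid bromide, whose acyl carbon reacts far faster than its alkyl bromide at –78 °C.

Step 6
Reactants: 12 (R)-4-benzyl-3-(2-bromoacetyl)-1,3-oxazolidin-2-one; 13 methyl 3-bromo-4-hydroxybenzoate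
Product: 14 methyl 4-{2-[(4R)-4-benzyl-2-oxo-1,3-oxazolidin-3-yl]-2-oxoethoxy}-3-bromobenzoate
Conditions: K2CO3, acetone, rt
Reagents that add atoms: none
Why: Williamson ether synthesis (SN2 at the activated α-bromo carbonyl carbon) with the weakly basic phenoxide of an acidified phenol, which should leave the imide and the methyl ester intact.

Step 7
Reactants: 14 ring A aryloxyacetyl imide; 9 ring B aldehyde
Product: 16 syn-aldol adduct (C8 R and C7 S in the imide), via Z-dibutylboron enolate 15 (not isolated)
Conditions: Bu2BOTf, Et3N, CH2Cl2, –78 → 0 °C; 9, –78 → 0 °C; pH 7 buffer, MeOH, H2O2, 0 °C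
Reagents that add atoms: dibutylboron triflate, CCCCB(CCCC)OS(=O)(=O)C(F)(F)F (boron retained only in intermediate 15)
Why: Evans syn-aldol reaction in which the Z-boron enolate reacts through a Zimmerman–Traxler chair with the oxazolidinone carbonyl turned away and the aldehyde on the enolate face opposite the benzyl group, so the (R)-auxiliary sets C8 and C7 together in the syn (threo) relationship with C7 as S.

Step 8
Reactants: 16 syn-aldol adduct
Product: 17 1,3-diol (C7 S, C8 S) with ring A methyl ester and C8'/C9' acetonide intact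
Conditions: NaBH4, THF/H2O (4:1), 0 °C → rt
Reagents that add atoms: none
Why: Reductive cleavage of the N-acyl oxazolidinone by borohydride in wet THF, the imide being far more electrophilic than the aryl methyl ester; no stereocentre is touched (C8 becomes S only through the CIP priorities).

Step 9
Reactants: 17 1,3-diol acetonide
Product: 18 tetraol (free OH at C7, C9, C8', C9')
Conditions: AcOH/H2O (4:1), 40 °C
Reagents that add atoms: none
Why: Acid-catalysed ketal hydrolysis, in which the isopropylidene ketal ionises through a tertiary oxocarbenium ion far faster than the formaldehyde-derived MOM acetals, so dilute acetic acid should free the C8'/C9' diol selectively.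

Step 10
Reactants: 18 tetraol
Product: 19 open-chain dibromo diol with C9 and C9' as TBS ethers (C7 S, C8 S, C7' R, C8' S)
Conditions: TBSCl (2.2 equiv), imidazole, CH2Cl2/DMF, –20 → 0 °C
Reagents that add atoms: tert-butyldimethylsilyl chloride, CC(C)(C)[Si](C)(C)Cl
Why: Sterically controlled silylation, the two primary hydroxyls reacting much faster with TBSCl/imidazole than the hindered secondary hydroxyls at C7 and C8'.

Step 11
Reactants: 19 open-chain dibromo diol
Product: 22 fully protected bis-benzodioxane with ring A methyl ester, via ring A monocyclised bromo alcohol 20 (not isolated), via ring B monocyclised bromo alcohol 21 (not isolated)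
Conditions: CuI (20 mol %), 3,4,7,8-tetramethyl-1,10-phenanthroline (40 mol %), Cs2CO3 (4 equiv), toluene (0.02 M), 110 °C, Ar
Reagents that add atoms: none
Why: Each caesium alkoxide is passed to phenanthroline-ligated monovalent copper, the copper alkoxide adds oxidatively into the C–Br bond ortho to the existing aryl ether oxygen to give a six-membered trivalent copper aryl alkoxide chelate, and reductive elimination forms the aryl–oxygen bond. The closest known reaction type is the intramolecular Ullmann-type copper-catalysed O-arylation of secondary alcohols by ortho-bromoaryl ethers that gives 2,3-disubstituted 1,4-benzodioxanes, here run at two sites in one flask. The ring A dioxane closes by attack of the C7 oxygen on a5 (bond a5–O, six-membered closure in the 6-exo mode with the C–Br bond outside the new ring) and the ring B dioxane by attack of the C8' oxygen on b5 (bond b5–O, same mode), passing through 20 or 21 according to which site reacts first. No stereocentre is created: only O–H and aryl C–Br bonds are broken, so C7, C8, C7' and C8' are carried over with retention, the threo C7/C8 pair giving the trans ring and the erythro C7'/C8' pair the cis ring. The step needs site selectivity and configurational integrity: each alkoxide can reach only the bromide that gives a six-membered ring (the crossed closures would need a 13-membered or a meta-bridged ring), and the basic, non-ionising medium together with the MOM-capped para oxygen of ring C should prevent benzylic ionisation or quinone-methide epimerisation at C7 and C7'.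

Step 12
Reactants: 22 bis-benzodioxane methyl ester
Product: 23 ring A benzylic alcohol
Conditions: i-Bu2AlH, CH2Cl2, –78 → –40 °C; Rochelle salt
Reagents that add atoms: none
Why: Hydride reduction of the aryl ester to the benzylic alcohol by i-Bu2AlH, to which silyl ethers, MOM acetals and the dioxane ethers are inert.

Step 13
Reactants: 23 ring A benzylic alcohol
Product: 24 ring A aryl aldehyde
Conditions: MnO2, CH2Cl2, rt
Reagents that add atoms: none
Why: MnO2 oxidation is selective for benzylic alcohols, stops at the aldehyde and is neutral, so no protecting group or stereocentre is at risk.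

Step 14
Reactants: 24 ring A aryl aldehyde
Product: 25 protected (E)-enal
Conditions: Ph3P=CHCHO, toluene, 80 °C
Reagents that add atoms: (triphenylphosphoranylidene)acetaldehyde, O=CC=P(c1ccccc1)(c1ccccc1)c1ccccc1
Why: Wittig reaction with the stabilised formylmethylene ylide should give the (E)-enal, the ylide reacting faster with the aryl aldehyde than with the conjugated product.

Step 15
Reactants: 25 protected (E)-enal
Product: 26 CNP0302404.1
Conditions: 3 M aq. HCl, THF/i-PrOH (1:1), 40 °C
Reagents that add atoms: none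
Why: Acid-catalysed hydrolysis removes both MOM acetals and both primary TBS ethers in one operation; the aqueous medium prevents acetalisation of the enal, and the mild temperature should keep the C7' benzylic ether from ionising.

**Compound list**

1 | 4-bromocatechol | Oc1ccc(Br)cc1O | starting material
2 | 4-bromo-1,2-bis(methoxymethoxy)benzene | COCOc1ccc(Br)cc1OCOC | intermediate
3 | (R)-(2,2-dimethyl-1,3-dioxolan-4-yl)methanol | OC[C@@H]1COC(C)(C)O1 | starting material
4 | (S)-2,2-dimethyl-1,3-dioxolane-4-carbaldehyde | O=C[C@@H]1COC(C)(C)O1 | intermediate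
5 | [3,4-bis(methoxymethoxy)phenyl]magnesium bromide | COCOc1ccc([Mg]Br)cc1OCOC | intermediate (not isolated)
6 | (R)-[3,4-bis(methoxymethoxy)phenyl][(4S)-2,2-dimethyl-1,3-dioxolan-4-yl]methanol (anti; C7' R, C8' S) | O[C@H](c1ccc(OCOC)c(OCOC)c1)[C@@H]1COC(C)(C)O1 | intermediate
7 | 3-bromo-4-fluorobenzaldehyde | O=Cc1ccc(F)c(Br)c1 | starting material
8 | sodium alkoxide of 6 | [Na+].[O-][C@H](c1ccc(OCOC)c(OCOC)c1)[C@@H]1COC(C)(C)O1 | intermediate (not isolated)
9 | 3-bromo-4-{(R)-[3,4-bis(methoxymethoxy)phenyl][(4S)-2,2-dimethyl-1,3-dioxolan-4-yl]methoxy}benzaldehyde | O=Cc1ccc(O[C@H](c2ccc(OCOC)c(OCOC)c2)[C@@H]2COC(C)(C)O2)c(Br)c1 | intermediate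
10 | (R)-4-benzyl-1,3-oxazolidin-2-one | O=C1N[C@H](Cc2ccccc2)CO1 | starting material
11 | lithium salt of 10 (N-lithiated) | [Li+].O=C1[N-][C@H](Cc2ccccc2)CO1 | intermediate (not isolated)
12 | (R)-4-benzyl-3-(2-bromoacetyl)-1,3-oxazolidin-2-one | O=C(CBr)N1[C@H](Cc2ccccc2)COC1=O | intermediate
13 | methyl 3-bromo-4-hydroxybenzoate | COC(=O)c1ccc(O)c(Br)c1 | starting material
14 | methyl 4-{2-[(4R)-4-benzyl-2-oxo-1,3-oxazolidin-3-yl]-2-oxoethoxy}-3-bromobenzoate | COC(=O)c1ccc(OCC(=O)N2[C@H](Cc3ccccc3)COC2=O)c(Br)c1 | intermediate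
15 | Z-dibutylboron enolate of 14 | CCCCB(CCCC)O/C(=C\Oc1ccc(C(=O)OC)cc1Br)N1[C@H](Cc2ccccc2)COC1=O | intermediate (not isolated)
16 | methyl 4-{[(2R,3S)-1-[(4R)-4-benzyl-2-oxo-1,3-oxazolidin-3-yl]-3-(3-bromo-4-{(R)-[3,4-bis(methoxymethoxy)phenyl][(4S)-2,2-dimethyl-1,3-dioxolan-4-yl]methoxy}phenyl)-3-hydroxy-1-oxopropan-2-yl]oxy}-3-bromobenzoate (syn aldol adduct) | COC(=O)c1ccc(O[C@@H](C(=O)N2[C@H](Cc3ccccc3)COC2=O)[C@@H](O)c2ccc(O[C@H](c3ccc(OCOC)c(OCOC)c3)[C@@H]3COC(C)(C)O3)c(Br)c2)c(Br)c1 | intermediate
17 | methyl 3-bromo-4-{[(1S,2S)-1-(3-bromo-4-{(R)-[3,4-bis(methoxymethoxy)phenyl][(4S)-2,2-dimethyl-1,3-dioxolan-4-yl]methoxy}phenyl)-1,3-dihydroxypropan-2-yl]oxy}benzoate | COC(=O)c1ccc(O[C@@H](CO)[C@@H](O)c2ccc(O[C@H](c3ccc(OCOC)c(OCOC)c3)[C@@H]3COC(C)(C)O3)c(Br)c2)c(Br)c1 | intermediate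
18 | methyl 3-bromo-4-{[(1S,2S)-1-(3-bromo-4-{[(1R,2S)-1-[3,4-bis(methoxymethoxy)phenyl]-2,3-dihydroxypropyl]oxy}phenyl)-1,3-dihydroxypropan-2-yl]oxy}benzoate (tetraol) | COC(=O)c1ccc(O[C@@H](CO)[C@@H](O)c2ccc(O[C@H](c3ccc(OCOC)c(OCOC)c3)[C@@H](O)CO)c(Br)c2)c(Br)c1 | intermediate
19 | open-chain dibromo diol: 18 with both primary hydroxyls (C9, C9') as TBS ethers, free OH at C7 (S) and C8' (S), C8 S, C7' R | COC(=O)c1ccc(O[C@@H](CO[Si](C)(C)C(C)(C)C)[C@@H](O)c2ccc(O[C@H](c3ccc(OCOC)c(OCOC)c3)[C@@H](O)CO[Si](C)(C)C(C)(C)C)c(Br)c2)c(Br)c1 | intermediate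
20 | ring A monocyclised bromo alcohol (trans dioxane on ring A closed, ring B bromide and C8' OH still open) | COC(=O)c1ccc2c(c1)O[C@@H](c1ccc(O[C@H](c3ccc(OCOC)c(OCOC)c3)[C@@H](O)CO[Si](C)(C)C(C)(C)C)c(Br)c1)[C@H](CO[Si](C)(C)C(C)(C)C)O2 | intermediate (not isolated)
21 | ring B monocyclised bromo alcohol (cis dioxane on ring B closed, ring A bromide and C7 OH still open) | COC(=O)c1ccc(O[C@@H](CO[Si](C)(C)C(C)(C)C)[C@@H](O)c2ccc3c(c2)O[C@@H](CO[Si](C)(C)C(C)(C)C)[C@@H](c2ccc(OCOC)c(OCOC)c2)O3)c(Br)c1 | intermediate (not isolated)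
22 | fully protected bis-benzodioxane methyl ester: trans ring A dioxane (C7 S, C8 S), cis ring B dioxane (C7' R, C8' S), two CH2OTBS, ring C bis-MOM | COC(=O)c1ccc2c(c1)O[C@@H](c1ccc3c(c1)O[C@@H](CO[Si](C)(C)C(C)(C)C)[C@@H](c1ccc(OCOC)c(OCOC)c1)O3)[C@H](CO[Si](C)(C)C(C)(C)C)O2 | intermediate
23 | benzylic alcohol (CH2OH on a1 in place of the ester of 22) | OCc1ccc2c(c1)O[C@@H](c1ccc3c(c1)O[C@@H](CO[Si](C)(C)C(C)(C)C)[C@@H](c1ccc(OCOC)c(OCOC)c1)O3)[C@H](CO[Si](C)(C)C(C)(C)C)O2 | intermediate
24 | aryl aldehyde (CHO on a1) | O=Cc1ccc2c(c1)O[C@@H](c1ccc3c(c1)O[C@@H](CO[Si](C)(C)C(C)(C)C)[C@@H](c1ccc(OCOC)c(OCOC)c1)O3)[C@H](CO[Si](C)(C)C(C)(C)C)O2 | intermediate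
25 | protected (E)-enal (bis-TBS, bis-MOM) | O=C/C=C/c1ccc2c(c1)O[C@@H](c1ccc3c(c1)O[C@@H](CO[Si](C)(C)C(C)(C)C)[C@@H](c1ccc(OCOC)c(OCOC)c1)O3)[C@H](CO[Si](C)(C)C(C)(C)C)O2 | intermediate
26 | CNP0302404.1, (2E)-3-[(2S,3S)-3-[(2R,3S)-2-(3,4-dihydroxyphenyl)-3-(hydroxymethyl)-2,3-dihydro-1,4-benzodioxin-6-yl]-2-(hydroxymethyl)-2,3-dihydro-1,4-benzodioxin-6-yl]prop-2-enal | O=C/C=C/c1ccc2c(c1)O[C@@H](c1ccc3c(c1)O[C@@H](CO)[C@@H](c1ccc(O)c(O)c1)O3)[C@H](CO)O2 | target

**Step count and risks**

Total step count: 15. Longest linear sequence: 12 steps (1 → 2 → 6 → 9 → 16 → 17 → 18 → 19 → 22 → 23 → 24 → 25 → 26).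

Steps most likely to fail:

1. Step 11. Oxidative addition into the two electron-rich, ortho-alkoxy aryl bromides may be slow, so that the second closure stalls. Meanwhile the hot carbonate medium allows silyl migration from a primary to the neighbouring secondary oxygen and displacement of an aryloxide by the adjacent alkoxide. The fallback sets out from 19 and reverses the polarity of the aryl partner. Miyaura borylation (B2pin2, PdCl2(dppf), KOAc, dioxane, 85 °C) should give the bis(pinacolboronate) diol F1. Chan–Lam oxidative etherification at room temperature (Cu(OAc)2, pyridine, 4 Å molecular sieves, O2, CH2Cl2) should then join the C7 and C8' hydroxyls to the arylboron carbons, returning to the route at 22.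

2. Step 4. The hindered secondary alkoxide may add reversibly to the formyl group and transfer hydride (Cannizzaro- or Oppenauer-type redox) faster than it displaces fluoride. The fallback sets out from 6 and uses 3-bromo-4-fluorobenzonitrile (NaH, DMF, 0 °C → rt) as an electrophile without a carbonyl group, giving the aryl ether nitrile F2. Reduction with i-Bu2AlH (toluene, –78 °C) and mild aqueous acidic hydrolysis of the aldimine should return to the route at 9.

3. Step 3. Facial selectivity in the addition to the α-alkoxy aldehyde may be poor, leaving an anti/syn mixture that is hard to separate. The fallback sets out from 6 as its mixture with the C7' epimer and replaces substrate control by catalyst control. Dess–Martin oxidation should give the aryl ketone F3. Corey–Bakshi–Shibata reduction with (R)-2-methyl-CBS-oxazaborolidine and BH3·SMe2, the aryl group acting as the larger substituent, should return to the route at 6 with C7' as R.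

**Further compounds**

F1 | step 11 | bis(pinacolboronate) diol: 19 with both bromines replaced by 4,4,5,5-tetramethyl-1,3,2-dioxaborolan-2-yl groups | COC(=O)c1ccc(O[C@@H](CO[Si](C)(C)C(C)(C)C)[C@@H](O)c2ccc(O[C@H](c3ccc(OCOC)c(OCOC)c3)[C@@H](O)CO[Si](C)(C)C(C)(C)C)c(B3OC(C)(C)C(C)(C)O3)c2)c(B2OC(C)(C)C(C)(C)O2)c1
F2 | step 4 | 3-bromo-4-{(R)-[3,4-bis(methoxymethoxy)phenyl][(4S)-2,2-dimethyl-1,3-dioxolan-4-yl]methoxy}benzonitrile | N#Cc1ccc(O[C@H](c2ccc(OCOC)c(OCOC)c2)[C@@H]2COC(C)(C)O2)c(Br)c1
F3 | step 3 | [3,4-bis(methoxymethoxy)phenyl][(4S)-2,2-dimethyl-1,3-dioxolan-4-yl]methanone | O=C(c1ccc(OCOC)c(OCOC)c1)[C@@H]1COC(C)(C)O1
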